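**Plan**
Labels (lignan numbering): oxolane C2, C3, C4, C5 = C7', C8', C8, C9. The CH2OH carbon is C9' and the carbinol carbon is C7. Ring A is the oxolane and ring B is a temporary lactone.
Retrosynthetic cuts, in order: the O-benzyl group; C9'H2OH and C7–OH retro-reduced to a γ-lactone C9'(=O)–O–C7 (ring B); the aryl–C7' bond; the acetal bonds at C7' and the C7'–C8' bond (formyl carbon); the lactone shift from O–C7 back to O–C9; the C7–C8 bond (aldol).
Enabling feature: C7' carries the ring-A oxygen, so it can be raised to an acetal or oxocarbenium carbon. The arms on C8' and C8 are cis on ring A and form the 1,4-diol O–C7–C8–C8'–C9'–O. Tying that diol as a lactone gives a cis-fused 3,7-dioxabicyclo[3.3.0]octane whose open convex face is the face trans to C9'.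
Forward order: aldol chain, lactone on O–C9, lactone moved to O–C7 (ring B), formylation and acetal closure (ring A), aryl group joined at C7', LiAlH4 opens ring B and removes the carbamate, debenzylation.
Stereochemistry: C7 and C8 come from one L-proline-catalysed anti cross-aldol. C8' is relayed from C8 by the cis ring fusion. C7' is relayed by convex-face attack on the bicyclic cation.

Key step: step 7

Remark: acetal 12 is expected as a mixture of anomers at C7' (the exo-methoxy anomer is drawn), and 11 is drawn as its hydroxymethylidene tautomer with undefined alkene geometry. Both features disappear on ring closure or in cation 16, so the mixtures are carried on as such.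

Step 1
Reactants: 1 vanillin (4-hydroxy-3-methoxybenzaldehyde)
Product: 2 4-formyl-2-methoxyphenyl N,N-diethylcarbamate
Conditions: Et2NC(O)Cl, K2CO3, MeCN, 60 °C
Reagents that add atoms: N,N-diethylcarbamoyl chloride, CCN(CC)C(=O)Cl
Why: O-acylation of the phenoxide (Schotten–Baumann-type carbamoylation) installs an acid- and base-stable, electron-poor phenol mask that makes the aldehyde more electrophilic, later suppresses benzylic ionisation at C7 and is removed by LiAlH4, and no stereocenter is formed.

Step 2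
Reactants: 2 4-formyl-2-methoxyphenyl N,N-diethylcarbamate; 3 methyl 4-oxobutanoate
Product: 6 (4R)-4-{(R)-[4-(diethylcarbamoyloxy)-3-methoxyphenyl](hydroxy)methyl}oxolan-2-one, via aldol aldehyde 4 (not isolated), via diol ester 5 (not isolated)
Conditions: L-proline (20 mol %), DMF, 4 °C, slow addition of 3; then MeOH, NaBH4, −10 → 0 °C; aq. citric acid
Reagents that add atoms: none
Why: The proline-catalysed direct cross-aldol of an aldehyde donor with a non-enolisable aromatic aldehyde sets C7 and C8 together, because the (E)-enamine of 3 attacks the Re face of the hydrogen-bonded aldehyde to give the anti (7R) adduct, and immediate borohydride reduction prevents epimerisation while the primary alkoxide closes the γ-lactone.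

Step 3
Reactants: 6 (4R)-4-{(R)-[4-(diethylcarbamoyloxy)-3-methoxyphenyl](hydroxy)methyl}oxolan-2-one
Product: 9 (3R,4R)-3-{[(tert-butyldimethylsilyl)oxy]methyl}-4-[4-(diethylcarbamoyloxy)-3-methoxyphenyl]-4-hydroxybutanoic acid, via lithium carboxylate 7 (not isolated), via bis-silyl compound 8 (not isolated)
Conditions: LiOH, THF–H2O, 23 °C, evaporate; TBSCl, imidazole, DMF, 0 °C; aq. citric acid (pH 4–5), 0 °C
Reagents that add atoms: lithium hydroxide, [Li+].[OH-]; tert-butyldimethylsilyl chloride, CC(C)(C)[Si](C)(C)Cl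
Why: Saponification frees both hydroxyl groups, silyl ether formation then selects the unhindered primary C9–OH over the secondary benzylic C7–OH, and the labile silyl ester is lost on aqueous work-up, which leaves C7–OH as the only partner for the carboxyl group without touching a stereocenter.

Step 4
Reactants: 9 (3R,4R)-3-{[(tert-butyldimethylsilyl)oxy]methyl}-4-[4-(diethylcarbamoyloxy)-3-methoxyphenyl]-4-hydroxybutanoic acid
Product: 10 (4R,5R)-4-{[(tert-butyldimethylsilyl)oxy]methyl}-5-[4-(diethylcarbamoyloxy)-3-methoxyphenyl]oxolan-2-one (4,5-cis)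
Conditions: EDC·HCl, DMAP (cat.), CH2Cl2, 0 → 23 °C
Reagents that add atoms: none
Why: Steglich-type carbodiimide lactonisation is an acyl substitution that leaves the C7–O bond intact, so it should place the lactone on the benzylic oxygen with retention and give the cis γ-lactone that becomes ring B.

Step 5
Reactants: 10 (4R,5R)-4-{[(tert-butyldimethylsilyl)oxy]methyl}-5-[4-(diethylcarbamoyloxy)-3-methoxyphenyl]oxolan-2-one
Product: 12 (3R,3aR,6S,6aS)-3-[4-(diethylcarbamoyloxy)-3-methoxyphenyl]-6-methoxytetrahydro-1H,3H-furo[3,4-c]furan-1-one, via formyl lactone 11 (not isolated)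
Conditions: LiN(iPr)2, THF, −78 °C; HCO2Et, −78 → −20 °C; 1 M aq. HCl, 0 °C; crude 11: CSA (10 mol %), MeOH, 23 °C, Et3N quench
Reagents that add atoms: ethyl formate, CCOC=O; methanol, CO
Why: A crossed Claisen formylation of the lactone enolate brings in C7' at the aldehyde level, and acid methanolysis removes the silyl group so that C9–OH closes on the formyl group (5-exo-trig) to the mixed acetal, while the epimerisable C8' settles in the only attainable cis ring fusion under control of C8.

Step 6
Reactants: 13 [4-(benzyloxy)-3-methoxyphenyl]boronic acid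
Product: 14 potassium [4-(benzyloxy)-3-methoxyphenyl]trifluoroborate
Conditions: KHF2, MeOH–H2O, 23 °C
Reagents that add atoms: potassium hydrogen difluoride, F.[F-].[K+]
Why: This is the standard conversion of a boronic acid into its crystalline potassium trifluoroborate and it forms no stereocenter.

Step 7
Reactants: 12 (3R,3aR,6S,6aS)-3-[4-(diethylcarbamoyloxy)-3-methoxyphenyl]-6-methoxytetrahydro-1H,3H-furo[3,4-c]furan-1-one; 14 potassium [4-(benzyloxy)-3-methoxyphenyl]trifluoroborate
Product: 17 (3R,3aR,6S,6aS)-6-[4-(benzyloxy)-3-methoxyphenyl]-3-[4-(diethylcarbamoyloxy)-3-methoxyphenyl]tetrahydro-1H,3H-furo[3,4-c]furan-1-one, via aryldifluoroborane 15 (not isolated), via oxocarbenium ion 16 (not isolated)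
Conditions: 14 (1.3 equiv), BF3·OEt2 (4 equiv), CH2Cl2–MeCN, −30 → 0 °C
Reagents that add atoms: none
Why: BF3 abstracts fluoride from 14 to give aryldifluoroborane 15, which together with BF3 takes the methoxy group from C7' of 12; the resulting contact pair of oxocarbenium ion 16 (C7'=O+ in ring A) and an aryl(methoxy)difluoroborate collapses by ipso attack of the boron-bearing arene carbon on C7' with loss of boron. The closest known reaction type is the BF3-promoted coupling of potassium aryltrifluoroborates with acetals, a relative of Lewis-acid C-aryl glycosylation and of the acid-mediated arylation of furofuran lactols. No ring is closed in this step, because rings A and B are already in place and act as the control element. The new stereocenter C7' is set by attack on the convex face of the cis-fused 3,7-dioxabicyclo[3.3.0]octane (the face of H8 and H8'), since the concave face is closed by ring B and its endo aryl group, and this places the new aryl group exo and therefore trans to C9'; C8' is acidic and may be lost reversibly to the enol ether, but it can return only as the cis fusion dictated by C8. The step needs ionisation at the acetal carbon and not at the benzylic lactone C7–O bond, which the electron-poor carbamoyloxy group para to C7 secures, and it needs bonding at the arene carbon para to the benzyloxy group, which the C–B bond secures. The borate does not add to the lactone or carbamate carbonyl groups, so no further protection is required.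

Step 8
Reactants: 17 (3R,3aR,6S,6aS)-6-[4-(benzyloxy)-3-methoxyphenyl]-3-[4-(diethylcarbamoyloxy)-3-methoxyphenyl]tetrahydro-1H,3H-furo[3,4-c]furan-1-one
Product: 18 4-[(R)-{(3R,4R,5S)-5-[4-(benzyloxy)-3-methoxyphenyl]-4-(hydroxymethyl)oxolan-3-yl}(hydroxy)methyl]-2-methoxyphenol
Conditions: LiAlH4, THF, 0 → 40 °C; aq. potassium sodium tartrate (neutral work-up)
Reagents that add atoms: none
Why: Hydride reduction of the γ-lactone opens the tether to the primary C9' alcohol and the benzylic C7 alcohol without breaking the C7–O bond (retention), and the same reagent cleaves the aryl carbamate to the phenoxide.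

Step 9
Reactants: 18 4-[(R)-{(3R,4R,5S)-5-[4-(benzyloxy)-3-methoxyphenyl]-4-(hydroxymethyl)oxolan-3-yl}(hydroxy)methyl]-2-methoxyphenol
Product: 19 target
Conditions: H2 (1 atm), 10% Pd/C, EtOAc–EtOH, 23 °C, stopped after one equivalent of H2
Reagents that add atoms: none
Why: Catalytic hydrogenolysis cleaves the aryl benzyl ether much faster than the secondary benzylic alcohol or the cyclic benzylic ether under neutral conditions, so the stereocenters should remain untouched.

**Compound list**
1 | vanillin (4-hydroxy-3-methoxybenzaldehyde) | COc1cc(C=O)ccc1O | starting material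
2 | 4-formyl-2-methoxyphenyl N,N-diethylcarbamate | CCN(CC)C(=O)Oc1ccc(C=O)cc1OC | intermediate
3 | methyl 4-oxobutanoate | COC(=O)CCC=O | starting material
4 | methyl (3S,4R)-4-[4-(diethylcarbamoyloxy)-3-methoxyphenyl]-3-formyl-4-hydroxybutanoate (aldol aldehyde) | O=C[C@H]([C@@H](O)c1ccc(OC(=O)N(CC)CC)c(OC)c1)CC(=O)OC | intermediate
5 | methyl (3R,4R)-4-[4-(diethylcarbamoyloxy)-3-methoxyphenyl]-4-hydroxy-3-(hydroxymethyl)butanoate (diol ester) | OC[C@H]([C@@H](O)c1ccc(OC(=O)N(CC)CC)c(OC)c1)CC(=O)OC | intermediate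
6 | (4R)-4-{(R)-[4-(diethylcarbamoyloxy)-3-methoxyphenyl](hydroxy)methyl}oxolan-2-one | O=C1OC[C@H]([C@@H](O)c2ccc(OC(=O)N(CC)CC)c(OC)c2)C1 | intermediate
7 | lithium (3R,4R)-4-[4-(diethylcarbamoyloxy)-3-methoxyphenyl]-4-hydroxy-3-(hydroxymethyl)butanoate | OC[C@H]([C@@H](O)c1ccc(OC(=O)N(CC)CC)c(OC)c1)CC(=O)[O-].[Li+] | intermediate
8 | tert-butyldimethylsilyl (3R,4R)-3-{[(tert-butyldimethylsilyl)oxy]methyl}-4-[4-(diethylcarbamoyloxy)-3-methoxyphenyl]-4-hydroxybutanoate | CC(C)(C)[Si](C)(C)OC[C@H]([C@@H](O)c1ccc(OC(=O)N(CC)CC)c(OC)c1)CC(=O)O[Si](C)(C)C(C)(C)C | intermediate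
9 | (3R,4R)-3-{[(tert-butyldimethylsilyl)oxy]methyl}-4-[4-(diethylcarbamoyloxy)-3-methoxyphenyl]-4-hydroxybutanoic acid | CC(C)(C)[Si](C)(C)OC[C@H]([C@@H](O)c1ccc(OC(=O)N(CC)CC)c(OC)c1)CC(=O)O | intermediate
10 | (4R,5R)-4-{[(tert-butyldimethylsilyl)oxy]methyl}-5-[4-(diethylcarbamoyloxy)-3-methoxyphenyl]oxolan-2-one (4,5-cis) | CC(C)(C)[Si](C)(C)OC[C@H]([C@@H](O1)c2ccc(OC(=O)N(CC)CC)c(OC)c2)CC1=O | intermediate
11 | (4R,5R)-4-{[(tert-butyldimethylsilyl)oxy]methyl}-5-[4-(diethylcarbamoyloxy)-3-methoxyphenyl]-3-(hydroxymethylidene)oxolan-2-one (formyl lactone, enol tautomer) | CC(C)(C)[Si](C)(C)OC[C@H]([C@@H](O1)c2ccc(OC(=O)N(CC)CC)c(OC)c2)C(=CO)C1=O | intermediate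
12 | (3R,3aR,6S,6aS)-3-[4-(diethylcarbamoyloxy)-3-methoxyphenyl]-6-methoxytetrahydro-1H,3H-furo[3,4-c]furan-1-one (cis-fused, 3-aryl endo, 6-methoxy exo drawn) | CO[C@H]1OC[C@H]([C@@H](O3)c2ccc(OC(=O)N(CC)CC)c(OC)c2)[C@@H]1C3=O | intermediate
13 | [4-(benzyloxy)-3-methoxyphenyl]boronic acid | COc1cc(B(O)O)ccc1OCc2ccccc2 | starting material
14 | potassium [4-(benzyloxy)-3-methoxyphenyl]trifluoroborate | [K+].F[B-](F)(F)c1ccc(OCc2ccccc2)c(OC)c1 | intermediate
15 | [4-(benzyloxy)-3-methoxyphenyl]difluoroborane | FB(F)c1ccc(OCc2ccccc2)c(OC)c1 | intermediate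
16 | (3R,3aR,6aS)-3-[4-(diethylcarbamoyloxy)-3-methoxyphenyl]-1-oxo-3,3a,4,6a-tetrahydro-1H-furo[3,4-c]furan-5-ium (oxocarbenium ion) | [CH]1=[O+]C[C@H]([C@@H](O3)c2ccc(OC(=O)N(CC)CC)c(OC)c2)[C@@H]1C3=O | intermediate
17 | (3R,3aR,6S,6aS)-6-[4-(benzyloxy)-3-methoxyphenyl]-3-[4-(diethylcarbamoyloxy)-3-methoxyphenyl]tetrahydro-1H,3H-furo[3,4-c]furan-1-one (3-aryl endo, 6-aryl exo) | COc1cc([C@H]2OC[C@H]([C@@H](O5)c3ccc(OC(=O)N(CC)CC)c(OC)c3)[C@@H]2C5=O)ccc1OCc4ccccc4 | intermediate
18 | 4-[(R)-{(3R,4R,5S)-5-[4-(benzyloxy)-3-methoxyphenyl]-4-(hydroxymethyl)oxolan-3-yl}(hydroxy)methyl]-2-methoxyphenol | COc1cc([C@H]2OC[C@H]([C@@H](O)c3ccc(O)c(OC)c3)[C@@H]2CO)ccc1OCc4ccccc4 | intermediate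
19 | 4-[(2S,3R,4R)-4-[(R)-hydroxy(4-hydroxy-3-methoxyphenyl)methyl]-3-(hydroxymethyl)oxolan-2-yl]-2-methoxyphenol | COc1cc([C@H]2OC[C@H]([C@@H](O)c3ccc(O)c(OC)c3)[C@@H]2CO)ccc1O | target

Total step count: 9. Longest linear sequence: 8 (steps 1–5 and 7–9; step 6 is a one-step side branch).

**Steps most likely to fail**

Step 7. Proton loss from C8' of cation 16 to the conjugated enol ether may outrun aryl transfer. Attack of the cation at an arene carbon other than the boron-bearing one would also erode regiocontrol. The fallback sets out from 12 and comes back at 17, and it makes the elimination part of the plan. CSA in toluene at 80 °C with removal of methanol should convert 12 into the bicyclic β-alkoxyacrylate (3R,3aR)-3-[4-(diethylcarbamoyloxy)-3-methoxyphenyl]-3a,4-dihydro-1H,3H-furo[3,4-c]furan-1-one F1. Boronic acid 13 is then added to it under neutral conditions in a Hayashi–Miyaura 1,4-addition ([Rh(cod)OH]2, dioxane–H2O, 50 °C), a reaction type known for glycal-derived enones and chromones. Arylrhodation on the face of H8, followed by protonation of the rhodium enolate to the cis fusion, should give 17 with the same two stereocenters.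

Step 2. Self-aldolisation of donor 3 may dominate if addition to the aromatic aldehyde is slow, and the anti selectivity may erode. The fallback sets out from 2 and comes back at 10, and it replaces organocatalysis by an auxiliary-controlled aldol that also makes steps 3 and 4 unnecessary.
- (R)-4-Benzyloxazolidin-2-one is N-acylated (n-BuLi, then methyl 4-chloro-4-oxobutanoate, THF, −78 °C) to methyl 4-[(4R)-4-benzyl-2-oxo-1,3-oxazolidin-3-yl]-4-oxobutanoate F2.
- The MgCl2-catalysed Evans-type anti-aldol with 2 (Et3N, TMSCl, EtOAc, 23 °C) proceeds through the chelated (Z)-enolate, attacked on the face away from the benzyl group. It should give methyl (3S,4R)-3-{[(4R)-4-benzyl-2-oxo-1,3-oxazolidin-3-yl]carbonyl}-4-[4-(diethylcarbamoyloxy)-3-methoxyphenyl]-4-(trimethylsilyloxy)butanoate F3.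
- TFA in MeOH–CH2Cl2 removes the silyl group and closes the lactone directly on O–C7, giving (4R)-4-benzyl-3-{[(2R,3S)-2-[4-(diethylcarbamoyloxy)-3-methoxyphenyl]-5-oxooxolan-3-yl]carbonyl}-1,3-oxazolidin-2-one F4.
- LiOH/H2O2 cleaves the auxiliary to (2R,3S)-2-[4-(diethylcarbamoyloxy)-3-methoxyphenyl]-5-oxooxolane-3-carboxylic acid F5.
- BH3·SMe2 reduces only the acid to (4R,5R)-5-[4-(diethylcarbamoyloxy)-3-methoxyphenyl]-4-(hydroxymethyl)oxolan-2-one F6, and TBSCl with imidazole gives 10.

Step 9. Hydrogenolysis may continue beyond the benzyl ether into the C7–OH bond or the benzylic C7'–O bond of ring A. The fallback sets out from 17 and comes back at 19, and it removes the benzyl group without hydrogen before the sensitive benzylic alcohol exists. BCl3 with pentamethylbenzene as cation scavenger (CH2Cl2, −78 °C) should give (3R,3aR,6S,6aS)-3-[4-(diethylcarbamoyloxy)-3-methoxyphenyl]-6-(4-hydroxy-3-methoxyphenyl)tetrahydro-1H,3H-furo[3,4-c]furan-1-one F7. LiAlH4 (THF, 0 → 40 °C, neutral tartrate work-up) then opens the lactone and cleaves the carbamate in one operation to give 19.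

**Further compounds**
F1 | step 7 | (3R,3aR)-3-[4-(diethylcarbamoyloxy)-3-methoxyphenyl]-3a,4-dihydro-1H,3H-furo[3,4-c]furan-1-one | C=1OC[C@H]([C@@H](O3)c2ccc(OC(=O)N(CC)CC)c(OC)c2)C=1C3=O
F2 | step 2 | methyl 4-[(4R)-4-benzyl-2-oxo-1,3-oxazolidin-3-yl]-4-oxobutanoate | COC(=O)CCC(=O)N1[C@H](Cc2ccccc2)COC1=O
F3 | step 2 | methyl (3S,4R)-3-{[(4R)-4-benzyl-2-oxo-1,3-oxazolidin-3-yl]carbonyl}-4-[4-(diethylcarbamoyloxy)-3-methoxyphenyl]-4-(trimethylsilyloxy)butanoate | O=C1OC[C@@H](Cc2ccccc2)N1C(=O)[C@H]([C@@H](O[Si](C)(C)C)c3ccc(OC(=O)N(CC)CC)c(OC)c3)CC(=O)OC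
F4 | step 2 | (4R)-4-benzyl-3-{[(2R,3S)-2-[4-(diethylcarbamoyloxy)-3-methoxyphenyl]-5-oxooxolan-3-yl]carbonyl}-1,3-oxazolidin-2-one | O=C1OC[C@@H](Cc2ccccc2)N1C(=O)[C@H]([C@@H](O5)c3ccc(OC(=O)N(CC)CC)c(OC)c3)CC5=O
F5 | step 2 | (2R,3S)-2-[4-(diethylcarbamoyloxy)-3-methoxyphenyl]-5-oxooxolane-3-carboxylic acid | OC(=O)[C@H]([C@@H](O1)c2ccc(OC(=O)N(CC)CC)c(OC)c2)CC1=O
F6 | step 2 | (4R,5R)-5-[4-(diethylcarbamoyloxy)-3-methoxyphenyl]-4-(hydroxymethyl)oxolan-2-one | OC[C@H]([C@@H](O1)c2ccc(OC(=O)N(CC)CC)c(OC)c2)CC1=O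
F7 | step 9 | (3R,3aR,6S,6aS)-3-[4-(diethylcarbamoyloxy)-3-methoxyphenyl]-6-(4-hydroxy-3-methoxyphenyl)tetrahydro-1H,3H-furo[3,4-c]furan-1-one | COc1cc([C@H]2OC[C@H]([C@@H](O5)c3ccc(OC(=O)N(CC)CC)c(OC)c3)[C@@H]2C5=O)ccc1O
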